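The numbers in the tables are calculated on assumed constants, and the scatter is random.

Hold the time at 40 h and let the temperature differ between the flasks. Then keep a ledger of the starting material in each flask.

in all of them: starting material 0.40 M
- noon: protic impurity 0.10 M; temperature 58 °C; run made earlier
- summer: protic impurity 0.40 M; temperature 74 °C; run made earlier
- violet: protic impurity 0.200 M; temperature 50 °C; time 40 h
- amber: protic impurity 0.200 M; temperature 80 °C; time 40 h
- red: protic impurity 0.200 M; temperature 65 °C; time 40 h

| run | time / h | product / % | starting material / % |
|---|---|---|---|
| noon | 3.00 | 71.7 | 22.1 |
| noon | 6.00 | 85.5 | 7.5 |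
| noon | 12.0 | 86.2 | 3.2 |
| noon | 20.0 | 85.1 | 4.8 |
| noon | 40.0 | 81.9 | 3.6 |
| summer | 2.50 | 72.2 | 4.5 |
| summer | 5.00 | 68.7 | 2.2 |
| summer | 8.00 | 64.6 | 2.5 |
| summer | 10.0 | 60.8 | 3.1 |
| summer | 12.0 | 60.5 | 3.1 |

(standard deviation of a reading: 1 percentage point)

- the flask with the highest amount of product, in percent of the starting material charged ("all alike" if they lie within 1.5 percentage points) (violet / amber / red / all alike)
- final product, as a percentage of the starting material charged, in violet
- final product, as a percentage of the starting material charged, in amber
- final product, as a percentage of the starting material charged, in red



Every mole charged stands as starting material, as product, or in a missing entry, which is what the readings leave short of the charge. Assume that each missing mole took one protic impurity with it. Then the loss ceiling, c(protic impurity) over c(starting material), is the missing entry the impurity can pay for: 50.0% in violet, amber and red. So in these three flasks, on this assumption, impurity is the limiting reagent of the loss.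

Divide each missing entry by its run's ceiling to get the spent share of impurity. Noon reads 42.4% at 12.0 h and 58.0% at 40.0 h. Summer reads 23.3% at 2.50 h and 36.4% at 12.0 h. These are readings with their scatter. Take the spending constant on the impurity left: 0.0113 h⁻¹ in noon and 0.0197 h⁻¹ in summer. The two runs differ in impurity as well as temperature, but treat the gap as temperature. Carry the logarithm along a straight line in temperature, which gives 0.0243 h⁻¹ for amber. Open each recipe with the mean early share, 32.8%, and leave 3.35% as starting material.

First round: hold the spending steady. Amber then books 130% of its impurity, more than was charged. Second round: put the impurity left back in, so the spending decays exponentially. My reckoning then gives 70.5% product in violet, 59.3% in amber and 65.5% in red. I commit to violet as highest.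

The forecast gives 79% for violet, 42% for amber and 69% for red, and it concludes: “Violet should end highest.”

The flasks give 75.1% in violet, 54.3% in amber and 68.7% in red, so violet stands highest.

    starting material ⇌ product + released group (K = 8.70 M, k = 0.00310 min⁻¹, Ea = 110 kJ mol⁻¹, ΔH = −22.0 kJ mol⁻¹)
    starting material + protic impurity → quenched substrate (k = 0.00510 M⁻¹ min⁻¹, Ea = 73.0 kJ mol⁻¹)
    (constants at 50 °C)

Amber holds 43.0% quenched substrate after 40.0 h, which is 86.0% of its ceiling, and 14% of its impurity is left. Now take the neighbour of red with c(starting material) at 0.10 M. Its ceiling is 200%, above the whole charge of starting material. Starting material goes first there, with 0.87% left. Its quenched substrate, 21.3%, is 10.7% of that ceiling, 89.3% of its impurity remains, and its product ends at 77.8%.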